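**Assumption:** the target has no stereogenic centre (it is achiral), so "single enantiomer" is read as the single geometric isomer: E feruloyl alkene, E chalcone alkene, and Z side-chain alkene (CH2O cis to CH2Ar).

## Retrosynthetic overview

1. The last operation is only removal of four phenolic acetates; the ferulate ester is carried in from the start, so there is no late esterification.
2. Key disconnection: the benzylic CH2–CH= bond, made by a stereoretentive sp3–sp2 Negishi coupling between the benzylzinc of a complete chalcone and a ferulate-bearing (Z)-vinyl iodide. This avoids aryl prenylation/Claisen, SeO2 oxidation (which would give the wrong E isomer) and carbonyl olefination.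
3. The Z-trisubstituted alkene is set in one step from propargyl alcohol by hydroxyl-directed anti-carbomagnesiation/iodination; the Mg–O chelate forces I cis to CH2OH.
4. The chalcone comes from condensation of 2',4'-dihydroxy-3'-methylacetophenone with 4-hydroxybenzaldehyde; the 3'-CH3 is converted to CH2Br as the latent benzyl nucleophile.
5. No rings are formed: all three benzene rings are purchased.

## Route

**Step 1**
Reactants: 1 propargyl alcohol; 2 methylmagnesium bromide; 3 iodine
Product: 4 (Z)-3-iodo-2-methylprop-2-en-1-ol
Conditions: MeMgBr (2.5 equiv), CuI (10 mol%), THF/Et2O, –10 °C to rt; then I2, –10 °C to rt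
Reagents that add atoms: methylmagnesium bromide, C[Mg]Br (CH3); iodine, II (I)
Why: Cu-catalysed hydroxyl-directed anti-carbomagnesiation of a propargylic alcohol puts Me on C2 and Mg on C3 inside a five-membered oxamagnesacycle, so the C–Mg bond, and after stereoretentive iodinolysis the C–I bond, is necessarily cis to CH2O (Z).

**Step 2**
Reactants: 4 (Z)-3-iodo-2-methylprop-2-en-1-ol; 5 (E)-4-acetoxy-3-methoxycinnamic acid (O-acetylferulic acid)
Product: 6 (2Z)-3-iodo-2-methylprop-2-en-1-yl (2E)-3-(4-acetoxy-3-methoxyphenyl)prop-2-enoate
Conditions: 5, (COCl)2, cat. DMF, CH2Cl2, 0 °C to rt, concentrate; then 4, pyridine, CH2Cl2, 0 °C to rt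
Reagents that add atoms: O-acetylferulic acid (5), COc1cc(/C=C/C(=O)O)ccc1OC(C)=O
Why: acid-chloride esterification of a primary allylic alcohol touches neither alkene, so the Z-vinyl iodide and E-cinnamate are retained, and the acetate masks the phenol for the later organozinc step.

**Step 3**
Reactants: 7 2',4'-dihydroxy-3'-methylacetophenone; 8 4-hydroxybenzaldehyde
Product: 9 (2E)-1-(2,4-dihydroxy-3-methylphenyl)-3-(4-hydroxyphenyl)prop-2-en-1-one (3'-methylisoliquiritigenin)
Conditions: BF3·OEt2, 1,4-dioxane, rt; aqueous work-up (alternative: 50% KOH, EtOH, rt)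
Reagents that add atoms: 4-hydroxybenzaldehyde (8), O=Cc1ccc(O)cc1
Why: BF3-mediated Claisen–Schmidt aldol condensation works on free hydroxy-acetophenones and hydroxy-benzaldehydes (boron chelates the 2'-OH/C=O), and dehydration gives the thermodynamic E-enone.

**Step 4**
Reactants: 9 3'-methylisoliquiritigenin; 10 acetic anhydride
Product: 11 4-[(1E)-3-(2,4-diacetoxy-3-methylphenyl)-3-oxoprop-1-en-1-yl]phenyl acetate (triacetate of 9)
Conditions: Ac2O, pyridine, cat. DMAP, CH2Cl2, rt
Reagents that add atoms: acetic anhydride, CC(=O)OC(C)=O
Why: DMAP-catalysed O-acetylation caps all three phenols, including the H-bonded 2'-OH, which removes acidic protons and deactivates the rings towards electrophilic bromination in the next step.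

**Step 5**
Reactants: 11 triacetate; 12 N-bromosuccinimide
Product: 13 4-{(1E)-3-[2,4-diacetoxy-3-(bromomethyl)phenyl]-3-oxoprop-1-en-1-yl}phenyl acetate
Conditions: NBS (1.05 equiv), AIBN (5 mol%), PhCF3, 85 °C, visible light
Reagents that add atoms: N-bromosuccinimide, O=C1CCC(=O)N1Br (Br)
Why: Wohl–Ziegler radical bromination attacks the only benzylic C–H bonds, while the acyl/acetoxy-deactivated rings and the electron-poor enone alkene resist Br2 at the low concentration NBS maintains.

**Step 6 (key step)**
Reactants: 13 benzylic bromide; 6 (Z)-vinyl iodide ferulate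
Product: 14 (2Z)-4-{2,6-diacetoxy-3-[(2E)-3-(4-acetoxyphenyl)prop-2-enoyl]phenyl}-2-methylbut-2-en-1-yl (2E)-3-(4-acetoxy-3-methoxyphenyl)prop-2-enoate (tetra-O-acetyl gemichalcone A)
Conditions: 13, activated Zn dust, LiCl, THF, 0 °C to rt; then 6 (0.9 equiv), Pd(PPh3)4 (5 mol%), THF, rt
Reagents that add atoms: compound 6, COc1cc(/C=C/C(=O)OC/C(C)=C\I)ccc1OC(C)=O (everything except I)
Why: LiCl-mediated zinc insertion gives a benzylzinc bromide that tolerates esters, ketones and enones, and Negishi sp3–sp2 coupling with the alkenyl iodide proceeds with retention of alkene geometry (stereoretentive oxidative addition and reductive elimination, no β-hydrogen on the benzyl partner), so the Z geometry from step 1 is transferred intact.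

**Step 7**
Reactants: 14 tetra-O-acetyl gemichalcone A
Product: 15 gemichalcone A
Conditions: NH4OAc (excess), MeOH/THF/H2O, rt
Reagents that add atoms: none
Why: chemoselective solvolysis of aryl acetates (phenoxide leaving groups) is far faster than cleavage of the conjugated alkyl cinnamate ester, and these near-neutral conditions do not isomerise the alkenes or cyclise the 2'-hydroxychalcone.

## Compound list

1 | propargyl alcohol | C#CCO | starting material
2 | methylmagnesium bromide | C[Mg]Br | starting material (reagent)
3 | iodine | II | starting material (reagent)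
4 | (Z)-3-iodo-2-methylprop-2-en-1-ol | OC/C(C)=C\I | intermediate
5 | (E)-4-acetoxy-3-methoxycinnamic acid (O-acetylferulic acid) | COc1cc(/C=C/C(=O)O)ccc1OC(C)=O | starting material
6 | (2Z)-3-iodo-2-methylprop-2-en-1-yl (2E)-3-(4-acetoxy-3-methoxyphenyl)prop-2-enoate | COc1cc(/C=C/C(=O)OC/C(C)=C\I)ccc1OC(C)=O | intermediate
7 | 2',4'-dihydroxy-3'-methylacetophenone | CC(=O)c1ccc(O)c(C)c1O | starting material
8 | 4-hydroxybenzaldehyde | O=Cc1ccc(O)cc1 | starting material
9 | (2E)-1-(2,4-dihydroxy-3-methylphenyl)-3-(4-hydroxyphenyl)prop-2-en-1-one | Cc1c(O)ccc(C(=O)/C=C/c2ccc(O)cc2)c1O | intermediate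
10 | acetic anhydride | CC(=O)OC(C)=O | starting material (reagent)
11 | 4-[(1E)-3-(2,4-diacetoxy-3-methylphenyl)-3-oxoprop-1-en-1-yl]phenyl acetate | Cc1c(OC(C)=O)ccc(C(=O)/C=C/c2ccc(OC(C)=O)cc2)c1OC(C)=O | intermediate
12 | N-bromosuccinimide | O=C1CCC(=O)N1Br | starting material (reagent)
13 | 4-{(1E)-3-[2,4-diacetoxy-3-(bromomethyl)phenyl]-3-oxoprop-1-en-1-yl}phenyl acetate | BrCc1c(OC(C)=O)ccc(C(=O)/C=C/c2ccc(OC(C)=O)cc2)c1OC(C)=O | intermediate
14 | tetra-O-acetyl gemichalcone A | COc1cc(/C=C/C(=O)OC/C(C)=C\Cc2c(OC(C)=O)ccc(C(=O)/C=C/c3ccc(OC(C)=O)cc3)c2OC(C)=O)ccc1OC(C)=O | intermediate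
15 | gemichalcone A | COc1cc(/C=C/C(=O)OC/C(C)=C\Cc2c(O)ccc(C(=O)/C=C/c3ccc(O)cc3)c2O)ccc1O | target

Availability: 5 and 7 are taken as catalogue compounds. If not, each is one step from a commodity chemical: ferulic acid with Ac2O/pyridine for 5, and 2-methylresorcinol with AcOH/BF3·OEt2 for 7.

## Summary

**Total steps:** 7 (east arm: steps 1–2; west arm: steps 3–5; union: step 6; unveiling: step 7).
**Longest linear sequence:** 5 steps (7 → 9 → 11 → 13 → 14 → 15).

**Three steps most likely to fail, with fallbacks:**

1. **Step 6 (zinc insertion/Negishi union).** Risks are Wurtz homocoupling of the benzyl bromide, attack of the benzylzinc on the enone or ortho-acetates, Pd ionisation of the allylic ester, and Z/E erosion. Fallback: reverse the polarity. Convert 6 to the (Z)-alkenyl pinacolboronate by Miyaura borylation and couple it with benzyl bromide 13 by anhydrous Suzuki–Miyaura coupling, so no organozinc is ever generated on the chalcone fragment.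

2. **Step 5 (Wohl–Ziegler bromination in the presence of the chalcone).** Risks are Br2 addition to the enone alkene and α-bromination of the ketone. Fallback: change the order of events. Brominate 2,4-diacetoxy-3-methylacetophenone, which has no alkene, perform the Negishi coupling with 6, and build the chalcone last under non-hydrolytic conditions (silyl enol ether formation, Mukaiyama aldol with 4-acetoxybenzaldehyde, MsCl/Et3N dehydration).

3. **Step 7 (fourfold aryl-acetate removal next to an allylic ferulate).** Risks are ester transesterification, flavanone formation, and attack of the 4'-phenoxide on the allylic ester. Fallback: take the ester out of the deprotection. Couple 13 with the TBS ether of 4 instead of 6, strip the acetates and TBS group, and install the ferulate last by chemoselective Mitsunobu esterification of the primary allylic alcohol with unprotected ferulic acid (the carboxylic acid is the only sufficiently acidic pronucleophile).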